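Locants: azulene numbering of the target (C3 = C–CH3, C3a/C8a = ring fusion, C4 = CHOH, C5 = CH–chain, C6 = CH2, C7 = CHOH, C8 = C=CH2); chain C1′ (CHCH3), C2′ and C3′ (CHOAc).
Retrosynthesis: (a) the chain is cut at C3′–C4′, C2′–O, C1′–CH3 and C1′=C2′ back to a C5 ester; (b) C8=CH2 and C7–O are cut back to an 8-ketone whose C7 and C4 are joined by an oxygen bridge; (c) C6–C7 and C4–C5 are cut together, to methyl acrylate and a cyclopentene carrying a diazoacetyl group (C8, C7) on C8a and a formyl group (C4) on C3a; (d) the cyclopentene is cut at C2=C3 and C8a–C1, back to furan-2(5H)-one.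
Forward order: cyclopentene (steps 1–6); seven-membered ring, with a temporary 4,7-oxygen bridge and an 8-keto group, in one operation (step 7); bridge opened, C7–OH and C8=CH2 installed (steps 8–12); chain grown on C5 (steps 13–22).
Feature used: C7 and C4 both carry oxygen, lie 1,4 across the seven-membered ring and flank the CH2–CH unit C6–C5, and C8 can be a carbonyl; the chain C7–C8–C8a–C3a–C4 can therefore close through the C4 aldehyde oxygen to a six-membered carbonyl ylide with C7 and C4 as its ends, and the trans-fused cyclopentene decides which face the alkene takes.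
Stereochemistry: C3a from Rh/(S)-BINAP; C8a by trans alkylation; C4 and C5 in the cycloaddition (bridge cis to H-3a, ester exo); C7 by enolate oxidation anti to the C4/C5 groups; C1′ and C2′ from an (S)-oxazolidinone imide; C3′ by hydride addition anti to the 2′-acetoxy group.

Key step: step 7

Assumption: (S)-BINAP is taken to select the same face of the enoate in furan-2(5H)-one as it does in cyclic enones, which gives (S)-2; (R)-BINAP would be used if the sense proved opposite.
Abbreviations: TBS = tert-butyldimethylsilyl; Az = (3aS,4R,5S,7R,8aR)-4,7-bis(TBS-oxy)-3-methyl-8-methylidene-1,3a,4,5,6,7,8,8a-octahydroazulen-5-yl.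

Step 1
Reactants: 1 furan-2(5H)-one
Product: 2 (S)-4-(prop-1-en-2-yl)oxolan-2-one
Conditions: [Rh(cod)2]PF6 (3 mol %), (S)-BINAP (3.3 mol %), K[CH2=C(CH3)BF3] (2 equiv), toluene/H2O 20:1, 100 °C
Reagents that add atoms: potassium trifluoro(prop-1-en-2-yl)borate, [K+].C=C(C)[B-](F)(F)F
Why: Rhodium/bisphosphine-catalysed asymmetric 1,4-addition of an alkenylboron reagent to a cyclic enoate; the chiral ligand selects the enoate face and so sets C3a.

Step 2
Reactants: 2 (S)-4-(prop-1-en-2-yl)oxolan-2-one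
Product: 3 (3R,4S)-3-(prop-2-en-1-yl)-4-(prop-1-en-2-yl)oxolan-2-one
Conditions: LiN(i-Pr)2, THF, −78 °C; allyl bromide, −78 → −40 °C
Reagents that add atoms: allyl bromide, C=CCBr
Why: Lactone enolate alkylation; the electrophile enters anti to the neighbouring isopropenyl group, which sets C8a trans to C3a.

Step 3
Reactants: 3 (3R,4S)-3-(prop-2-en-1-yl)-4-(prop-1-en-2-yl)oxolan-2-one
Product: 5 (3R,4S)-4-(hydroxymethyl)-5-methyl-3-(prop-2-en-1-yl)hex-5-en-2-one, via cyclic hemiketal 4 (not isolated)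
Conditions: MeLi (1.05 equiv), THF, −78 °C; AcOH
Reagents that add atoms: methyllithium, [Li]C
Why: Single addition of an organolithium to a lactone stops at the hemiketal stage, and this opens on work-up to the γ-hydroxy methyl ketone; no stereocentre is touched.

Step 4
Reactants: 5 (3R,4S)-4-(hydroxymethyl)-5-methyl-3-(prop-2-en-1-yl)hex-5-en-2-one
Product: 6 1-[(1R,5S)-5-(hydroxymethyl)-4-methylcyclopent-3-en-1-yl]ethan-1-one
Conditions: second-generation Grubbs catalyst (3 mol %), CH2Cl2, 40 °C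
Reagents that add atoms: none
Why: Ring-closing metathesis of the allyl and isopropenyl groups closes the trisubstituted cyclopentene through the open-chain tautomer, driven by loss of ethene; the two stereocentres are not involved.

Step 5
Reactants: 6 1-[(1R,5S)-5-(hydroxymethyl)-4-methylcyclopent-3-en-1-yl]ethan-1-one
Product: 8 2-diazo-1-[(1R,5S)-5-(hydroxymethyl)-4-methylcyclopent-3-en-1-yl]ethan-1-one, via bis(trifluoroacetyl) intermediate 7 (not isolated)
Conditions: LiN(SiMe3)2 (2.2 equiv), THF, −78 °C; CF3CO2CH2CF3 (2.4 equiv); 5% aq HCl; then MeSO2N3, Et3N, H2O, MeCN, 25 °C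
Reagents that add atoms: methanesulfonyl azide, CS(=O)(=O)N=[N+]=[N-]
Why: Detrifluoroacetylative diazo transfer: the kinetic methyl enolate is C-trifluoroacetylated and the activated 1,3-diketone takes the diazo group from the sulfonyl azide with loss of the trifluoroacetyl group, while the hydroxyl is masked in passing as its trifluoroacetate and freed again by the aqueous amine.

Step 6
Reactants: 8 2-diazo-1-[(1R,5S)-5-(hydroxymethyl)-4-methylcyclopent-3-en-1-yl]ethan-1-one
Product: 9 (1S,5R)-5-(diazoacetyl)-2-methylcyclopent-2-ene-1-carbaldehyde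
Conditions: Dess–Martin periodinane (1.2 equiv), pyridine, CH2Cl2, 0 °C
Reagents that add atoms: none
Why: Periodinane oxidation of the primary alcohol is neutral and tolerated by diazo ketones, so the allylic α-stereocentre of the β,γ-unsaturated aldehyde should survive; the aldehyde is used at once.

Step 7
Reactants: 9 (1S,5R)-5-(diazoacetyl)-2-methylcyclopent-2-ene-1-carbaldehyde; 10 methyl prop-2-enoate
Product: 13 methyl (3aS,4S,5R,7S,8aR)-3-methyl-8-oxo-1,3a,4,5,6,7,8,8a-octahydro-4,7-epoxyazulene-5-carboxylate (ester exo), via carbonyl ylide 11 (not isolated), via endo ester 12 (not isolated)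
Conditions: Rh2(OAc)4 (1 mol %), methyl acrylate (5 equiv), CH2Cl2, 25 °C, slow addition of 9; evaporate; then NaOMe (0.2 equiv), MeOH, 0 °C
Reagents that add atoms: none
Why: Rh2(OAc)4 takes N2 from 9 and the aldehyde oxygen closes onto the rhodium-bound carbon C7 to give carbonyl ylide 11, which adds as a 1,3-dipole across the C=C of the acrylate, so that the chain C7–C8–C8a–C3a–C4 and the two alkene carbons become the seven-membered carbocycle, bridged by oxygen. The closest known reaction type is the tandem carbenoid cyclization–(3+2) cycloaddition of 1-diazoalkane-2,5-diones and related δ-carbonyl diazo ketones with electron-poor alkenes. The oxane ring closes by attack of the carbonyl oxygen on the carbenoid carbon (six-membered closure), and the oxolane ring (O, C7, C6, C5, C4) and with it the cycloheptane ring close in the concerted, suprafacial (3+2) addition. C4 and C7 are set by the face of the ylide: the alkene should add so that the new oxanone ring is a chair with both bonds of the trans-fused cyclopentene equatorial, which puts the oxygen bridge cis to H-3a and leaves C3a and C8a as they were. C5 is set by the exo orientation of the ester, favoured because the endo region is screened by the axial H-8a and the equatorial C3 substituent on C3a, and any endo ester 12 is epimerized by NaOMe at the ester α-carbon to the more stable exo ester 13. The step needs regioselectivity (acrylate CH2 to C7), which the polarization of the ylide secures, C7 next to the ketone being its nucleophilic end and the aldehyde-derived C4 its electrophilic end, and it needs ylide formation to beat cyclopropanation and C–H insertion, which the six-membered oxygen attack and the excess of acrylate secure.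

Step 8
Reactants: 13 methyl (3aS,4S,5R,7S,8aR)-3-methyl-8-oxo-1,3a,4,5,6,7,8,8a-octahydro-4,7-epoxyazulene-5-carboxylate
Product: 14 methyl (3aS,4S,5R,8aR)-4-hydroxy-3-methyl-8-oxo-1,3a,4,5,6,7,8,8a-octahydroazulene-5-carboxylate
Conditions: SmI2 (2.5 equiv), THF/MeOH 10:1, −78 °C
Reagents that add atoms: none
Why: Reductive cleavage of a C–O bond α to a ketone: the ketyl expels the bridging oxygen from C7, where it sits on the face opposite to the one the target needs, the oxygen stays on C4 with its configuration, and protonation gives the 8-ketone with C7 as CH2.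

Step 9
Reactants: 14 methyl (3aS,4S,5R,8aR)-4-hydroxy-3-methyl-8-oxo-1,3a,4,5,6,7,8,8a-octahydroazulene-5-carboxylate
Product: 15 methyl (3aS,4S,5R,8aR)-4-(TBS-oxy)-3-methyl-8-oxo-1,3a,4,5,6,7,8,8a-octahydroazulene-5-carboxylate
Conditions: t-BuMe2SiOTf, 2,6-lutidine, CH2Cl2, −78 °C
Reagents that add atoms: tert-butyldimethylsilyl trifluoromethanesulfonate, CC(C)(C)[Si](C)(C)OS(=O)(=O)C(F)(F)F
Why: Silylation of the secondary alcohol protects the C4 oxygen for the base and hydride steps that follow and adds bulk to the upper face of the ring; no stereocentre is touched.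

Step 10
Reactants: 15 methyl (3aS,4S,5R,8aR)-4-(TBS-oxy)-3-methyl-8-oxo-1,3a,4,5,6,7,8,8a-octahydroazulene-5-carboxylate
Product: 16 methyl (3aS,4S,5R,7R,8aR)-4-(TBS-oxy)-7-hydroxy-3-methyl-8-oxo-1,3a,4,5,6,7,8,8a-octahydroazulene-5-carboxylate
Conditions: KN(SiMe3)2 (1.1 equiv), THF, −78 °C; 2-(benzenesulfonyl)-3-phenyloxaziridine; AcOH
Reagents that add atoms: 2-(benzenesulfonyl)-3-phenyloxaziridine, O=S(=O)(c1ccccc1)N1OC1c1ccccc1
Why: Enolate hydroxylation with an N-sulfonyloxaziridine: kinetic deprotonation takes the C7 CH2 and not the ring-fusion CH (C8a), and oxygen transfer should occur on the face opposite the C5 ester and the C4 silyloxy group, which gives the 7R alcohol.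

Step 11
Reactants: 16 methyl (3aS,4S,5R,7R,8aR)-4-(TBS-oxy)-7-hydroxy-3-methyl-8-oxo-1,3a,4,5,6,7,8,8a-octahydroazulene-5-carboxylate
Product: 17 methyl (3aS,4S,5R,7R,8aR)-4,7-bis(TBS-oxy)-3-methyl-8-oxo-1,3a,4,5,6,7,8,8a-octahydroazulene-5-carboxylate
Conditions: t-BuMe2SiOTf, 2,6-lutidine, CH2Cl2, −78 °C
Reagents that add atoms: tert-butyldimethylsilyl trifluoromethanesulfonate, CC(C)(C)[Si](C)(C)OS(=O)(=O)C(F)(F)F
Why: Silylation of the α-hydroxy ketone under non-enolizing conditions keeps C7 and C8a intact.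

Step 12
Reactants: 17 methyl (3aS,4S,5R,7R,8aR)-4,7-bis(TBS-oxy)-3-methyl-8-oxo-1,3a,4,5,6,7,8,8a-octahydroazulene-5-carboxylate
Product: 18 methyl (3aS,4S,5R,7R,8aR)-4,7-bis(TBS-oxy)-3-methyl-8-methylidene-1,3a,4,5,6,7,8,8a-octahydroazulene-5-carboxylate
Conditions: Zn, CH2Br2, TiCl4, THF, 0 → 25 °C
Reagents that add atoms: dibromomethane, BrCBr
Why: Non-basic zinc/titanium methylenation converts hindered, enolizable ketones into methylene compounds without epimerizing the α-centres (C7, C8a) and leaves the ester alone.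

Step 13
Reactants: 18 methyl (3aS,4S,5R,7R,8aR)-4,7-bis(TBS-oxy)-3-methyl-8-methylidene-1,3a,4,5,6,7,8,8a-octahydroazulene-5-carboxylate
Product: 19 (3aS,4S,5R,7R,8aR)-4,7-bis(TBS-oxy)-3-methyl-8-methylidene-1,3a,4,5,6,7,8,8a-octahydroazulene-5-carbaldehyde
Conditions: i-Bu2AlH (1.1 equiv), CH2Cl2, −78 °C; aqueous potassium sodium tartrate
Reagents that add atoms: none
Why: Partial reduction of the methyl ester at low temperature stops at the aluminium hemiacetal, which is held by the neighbouring silyloxy group and releases the aldehyde on work-up.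

Step 14
Reactants: 20 (S)-4-benzyl-1,3-oxazolidin-2-one; 21 (diethoxyphosphoryl)acetic acid
Product: 23 diethyl {2-[(4S)-4-benzyl-2-oxo-1,3-oxazolidin-3-yl]-2-oxoethyl}phosphonate, via mixed pivalic anhydride 22 (not isolated)
Conditions: t-BuCOCl, Et3N, THF, −20 °C; then 20, LiCl, 25 °C
Reagents that add atoms: none
Why: N-Acylation of the oxazolidinone by a mixed anhydride under LiCl/Et3N activation gives the olefination reagent; the stereocentre of the auxiliary is not involved.

Step 15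
Reactants: 19 (3aS,4S,5R,7R,8aR)-4,7-bis(TBS-oxy)-3-methyl-8-methylidene-1,3a,4,5,6,7,8,8a-octahydroazulene-5-carbaldehyde; 23 diethyl {2-[(4S)-4-benzyl-2-oxo-1,3-oxazolidin-3-yl]-2-oxoethyl}phosphonate
Product: 24 (4S)-4-benzyl-3-[(2E)-3-Az-prop-2-enoyl]-1,3-oxazolidin-2-one
Conditions: LiCl, i-Pr2NEt, MeCN, 25 °C
Reagents that add atoms: none
Why: Horner–Wadsworth–Emmons olefination under mild LiCl/amine conditions gives the E-enoyl imide without epimerizing the α-stereocentre (C5) of the aldehyde.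

Step 16
Reactants: 24 (4S)-4-benzyl-3-[(2E)-3-Az-prop-2-enoyl]-1,3-oxazolidin-2-one
Product: 25 (4S)-4-benzyl-3-[(3S)-3-Az-butanoyl]-1,3-oxazolidin-2-one
Conditions: MeMgBr (1.5 equiv), CuBr·SMe2 (30 mol %), THF/Me2S, −78 → −20 °C
Reagents that add atoms: methylmagnesium bromide, C[Mg]Br
Why: Copper-catalysed conjugate addition under auxiliary control: in the chelated s-cis enoyl imide the benzyl group shields one face, so methyl adds to the other and sets C1′ as in the target.

Step 17
Reactants: 25 (4S)-4-benzyl-3-[(3S)-3-Az-butanoyl]-1,3-oxazolidin-2-one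
Product: 26 (4S)-4-benzyl-3-[(2S,3R)-3-Az-2-hydroxybutanoyl]-1,3-oxazolidin-2-one
Conditions: NaN(SiMe3)2 (1.2 equiv), THF, −78 °C; 2-(benzenesulfonyl)-3-phenyloxaziridine; AcOH
Reagents that add atoms: 2-(benzenesulfonyl)-3-phenyloxaziridine, O=S(=O)(c1ccccc1)N1OC1c1ccccc1
Why: Electrophilic hydroxylation of the chelated Z-enolate of the imide on the face opposite the benzyl group sets C2′ as S.

Step 18
Reactants: 26 (4S)-4-benzyl-3-[(2S,3R)-3-Az-2-hydroxybutanoyl]-1,3-oxazolidin-2-one
Product: 27 (2S,3R)-3-Az-2-hydroxy-N-methoxy-N-methylbutanamide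
Conditions: MeNH(OMe)·HCl (3 equiv), AlMe3 (3 equiv), CH2Cl2, 0 → 25 °C
Reagents that add atoms: N,O-dimethylhydroxylamine hydrochloride, CNOC.Cl
Why: Aluminium amide transamidation of the N-acyl oxazolidinone, helped by the free α-hydroxyl, gives the N-methoxy-N-methylamide and returns the auxiliary without touching C2′.

Step 19
Reactants: 27 (2S,3R)-3-Az-2-hydroxy-N-methoxy-N-methylbutanamide
Product: 28 (5S,6R)-6-Az-5-hydroxy-2-methylhept-2-en-4-one
Conditions: (CH3)2C=CHMgBr (3 equiv), THF, 0 °C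
Reagents that add atoms: (2-methylprop-1-en-1-yl)magnesium bromide, CC(C)=C[Mg]Br
Why: Grignard addition to an N-methoxy-N-methylamide stops at the chelated tetrahedral adduct and gives the enone on work-up; no stereocentre is formed.

Step 20
Reactants: 28 (5S,6R)-6-Az-5-hydroxy-2-methylhept-2-en-4-one
Product: 29 (2R,3S)-2-Az-6-methyl-4-oxohept-5-en-3-yl acetate
Conditions: Ac2O, pyridine, DMAP (cat.), CH2Cl2, 0 °C
Reagents that add atoms: acetic anhydride, CC(=O)OC(C)=O
Why: Acetylation installs the first target acetate and turns the α-oxygen into a non-chelating polar substituent for the reduction that follows.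

Step 21
Reactants: 29 (2R,3S)-2-Az-6-methyl-4-oxohept-5-en-3-yl acetate
Product: 31 (2R,3S,4S)-2-Az-6-methylhept-5-ene-3,4-diyl diacetate, via hydroxy acetate 30 (not isolated)
Conditions: LiBH(s-Bu)3 (1.2 equiv), THF, −78 °C; then Ac2O, pyridine, DMAP, 0 → 25 °C
Reagents that add atoms: acetic anhydride, CC(=O)OC(C)=O
Why: 1,2-Reduction of the enone by a bulky hydride should go through the open transition state with the C–OAc bond anti to the incoming hydride, which gives the 2′,3′-syn (3′S) alcohol, and acetylation in the same flask makes any acetyl shift between the two oxygens irrelevant.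

Step 22
Reactants: 31 (2R,3S,4S)-2-Az-6-methylhept-5-ene-3,4-diyl diacetate
Product: 32 (3aS,4R,5S,7R,8aR)-5-[(2R,3S,4S)-3,4-bis(acetyloxy)-6-methylhept-5-en-2-yl]-3-methyl-8-methylidene-1,3a,4,5,6,7,8,8a-octahydroazulene-4,7-diol
Conditions: HF·pyridine, pyridine, THF, 0 → 25 °C
Reagents that add atoms: none
Why: Buffered fluoride cleavage of both silyl ethers should leave the two acetates and the allylic alcohol untouched and give the target.

Compound list
1 | furan-2(5H)-one | O=C1OCC=C1 | starting material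
2 | (S)-4-(prop-1-en-2-yl)oxolan-2-one | O=C1OC[C@H](C(C)=C)C1 | intermediate
3 | (3R,4S)-3-(prop-2-en-1-yl)-4-(prop-1-en-2-yl)oxolan-2-one (3,4-trans) | O=C1OC[C@H](C(C)=C)[C@H]1CC=C | intermediate
4 | (3R,4S)-2-methyl-3-(prop-2-en-1-yl)-4-(prop-1-en-2-yl)oxolan-2-ol (cyclic hemiketal, C2 not defined) | CC1(O)OC[C@H](C(C)=C)[C@H]1CC=C | intermediate (not isolated)
5 | (3R,4S)-4-(hydroxymethyl)-5-methyl-3-(prop-2-en-1-yl)hex-5-en-2-one | CC(=O)[C@H](CC=C)[C@H](CO)C(C)=C | intermediate
6 | 1-[(1R,5S)-5-(hydroxymethyl)-4-methylcyclopent-3-en-1-yl]ethan-1-one (trans) | CC(=O)[C@@H]1CC=C(C)[C@H]1CO | intermediate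
7 | [(1S,5R)-2-methyl-5-(4,4,4-trifluoro-3-oxobutanoyl)cyclopent-2-en-1-yl]methyl trifluoroacetate | O=C(CC(=O)C(F)(F)F)[C@@H]1CC=C(C)[C@H]1COC(=O)C(F)(F)F | intermediate (not isolated)
8 | 2-diazo-1-[(1R,5S)-5-(hydroxymethyl)-4-methylcyclopent-3-en-1-yl]ethan-1-one | [N-]=[N+]=CC(=O)[C@@H]1CC=C(C)[C@H]1CO | intermediate
9 | (1S,5R)-5-(diazoacetyl)-2-methylcyclopent-2-ene-1-carbaldehyde | [N-]=[N+]=CC(=O)[C@@H]1CC=C(C)[C@H]1C=O | intermediate
10 | methyl prop-2-enoate | C=CC(=O)OC | starting material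
11 | cyclic carbonyl ylide (formyl oxygen of 9 bonded to C7; six-membered oxonium ylide trans-fused to the cyclopentene) | O=C1[CH-][O+]=C[C@@H]2C(C)=CC[C@@H]12 | intermediate (not isolated)
12 | methyl (3aS,4S,5S,7S,8aR)-3-methyl-8-oxo-1,3a,4,5,6,7,8,8a-octahydro-4,7-epoxyazulene-5-carboxylate (ester endo) | O=C1[C@@H]2C[C@H](C(=O)OC)[C@@H](O2)[C@@H]3C(C)=CC[C@@H]13 | intermediate (not isolated)
13 | methyl (3aS,4S,5R,7S,8aR)-3-methyl-8-oxo-1,3a,4,5,6,7,8,8a-octahydro-4,7-epoxyazulene-5-carboxylate (ester exo) | O=C1[C@@H]2C[C@@H](C(=O)OC)[C@@H](O2)[C@@H]3C(C)=CC[C@@H]13 | intermediate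
14 | methyl (3aS,4S,5R,8aR)-4-hydroxy-3-methyl-8-oxo-1,3a,4,5,6,7,8,8a-octahydroazulene-5-carboxylate | O=C1CC[C@@H](C(=O)OC)[C@@H](O)[C@@H]2C(C)=CC[C@@H]12 | intermediate
15 | methyl (3aS,4S,5R,8aR)-4-(TBS-oxy)-3-methyl-8-oxo-1,3a,4,5,6,7,8,8a-octahydroazulene-5-carboxylate | O=C1CC[C@@H](C(=O)OC)[C@@H](O[Si](C)(C)C(C)(C)C)[C@@H]2C(C)=CC[C@@H]12 | intermediate
16 | methyl (3aS,4S,5R,7R,8aR)-4-(TBS-oxy)-7-hydroxy-3-methyl-8-oxo-1,3a,4,5,6,7,8,8a-octahydroazulene-5-carboxylate | O=C1[C@H](O)C[C@@H](C(=O)OC)[C@@H](O[Si](C)(C)C(C)(C)C)[C@@H]2C(C)=CC[C@@H]12 | intermediate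
17 | methyl (3aS,4S,5R,7R,8aR)-4,7-bis(TBS-oxy)-3-methyl-8-oxo-1,3a,4,5,6,7,8,8a-octahydroazulene-5-carboxylate | O=C1[C@H](O[Si](C)(C)C(C)(C)C)C[C@@H](C(=O)OC)[C@@H](O[Si](C)(C)C(C)(C)C)[C@@H]2C(C)=CC[C@@H]12 | intermediate
18 | methyl (3aS,4S,5R,7R,8aR)-4,7-bis(TBS-oxy)-3-methyl-8-methylidene-1,3a,4,5,6,7,8,8a-octahydroazulene-5-carboxylate | C=C1[C@H](O[Si](C)(C)C(C)(C)C)C[C@@H](C(=O)OC)[C@@H](O[Si](C)(C)C(C)(C)C)[C@@H]2C(C)=CC[C@@H]12 | intermediate
19 | (3aS,4S,5R,7R,8aR)-4,7-bis(TBS-oxy)-3-methyl-8-methylidene-1,3a,4,5,6,7,8,8a-octahydroazulene-5-carbaldehyde | C=C1[C@H](O[Si](C)(C)C(C)(C)C)C[C@@H](C=O)[C@@H](O[Si](C)(C)C(C)(C)C)[C@@H]2C(C)=CC[C@@H]12 | intermediate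
20 | (S)-4-benzyl-1,3-oxazolidin-2-one | O=C1N[C@@H](Cc2ccccc2)CO1 | starting material
21 | (diethoxyphosphoryl)acetic acid | CCOP(=O)(CC(=O)O)OCC | starting material
22 | (diethoxyphosphoryl)acetic 2,2-dimethylpropanoic anhydride | CCOP(=O)(CC(=O)OC(=O)C(C)(C)C)OCC | intermediate (not isolated)
23 | diethyl {2-[(4S)-4-benzyl-2-oxo-1,3-oxazolidin-3-yl]-2-oxoethyl}phosphonate | CCOP(=O)(CC(=O)N1[C@@H](Cc2ccccc2)COC1=O)OCC | intermediate
24 | (4S)-4-benzyl-3-[(2E)-3-Az-prop-2-enoyl]-1,3-oxazolidin-2-one | C=C1[C@H](O[Si](C)(C)C(C)(C)C)C[C@@H](/C=C/C(=O)N3[C@@H](Cc4ccccc4)COC3=O)[C@@H](O[Si](C)(C)C(C)(C)C)[C@@H]2C(C)=CC[C@@H]12 | intermediate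
25 | (4S)-4-benzyl-3-[(3S)-3-Az-butanoyl]-1,3-oxazolidin-2-one | C=C1[C@H](O[Si](C)(C)C(C)(C)C)C[C@@H]([C@@H](C)CC(=O)N3[C@@H](Cc4ccccc4)COC3=O)[C@@H](O[Si](C)(C)C(C)(C)C)[C@@H]2C(C)=CC[C@@H]12 | intermediate
26 | (4S)-4-benzyl-3-[(2S,3R)-3-Az-2-hydroxybutanoyl]-1,3-oxazolidin-2-one | C=C1[C@H](O[Si](C)(C)C(C)(C)C)C[C@@H]([C@@H](C)[C@H](O)C(=O)N3[C@@H](Cc4ccccc4)COC3=O)[C@@H](O[Si](C)(C)C(C)(C)C)[C@@H]2C(C)=CC[C@@H]12 | intermediate
27 | (2S,3R)-3-Az-2-hydroxy-N-methoxy-N-methylbutanamide | C=C1[C@H](O[Si](C)(C)C(C)(C)C)C[C@@H]([C@@H](C)[C@H](O)C(=O)N(C)OC)[C@@H](O[Si](C)(C)C(C)(C)C)[C@@H]2C(C)=CC[C@@H]12 | intermediate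
28 | (5S,6R)-6-Az-5-hydroxy-2-methylhept-2-en-4-one | C=C1[C@H](O[Si](C)(C)C(C)(C)C)C[C@@H]([C@@H](C)[C@H](O)C(=O)C=C(C)C)[C@@H](O[Si](C)(C)C(C)(C)C)[C@@H]2C(C)=CC[C@@H]12 | intermediate
29 | (2R,3S)-2-Az-6-methyl-4-oxohept-5-en-3-yl acetate | C=C1[C@H](O[Si](C)(C)C(C)(C)C)C[C@@H]([C@@H](C)[C@H](OC(C)=O)C(=O)C=C(C)C)[C@@H](O[Si](C)(C)C(C)(C)C)[C@@H]2C(C)=CC[C@@H]12 | intermediate
30 | (2R,3S,4S)-2-Az-4-hydroxy-6-methylhept-5-en-3-yl acetate | C=C1[C@H](O[Si](C)(C)C(C)(C)C)C[C@@H]([C@@H](C)[C@H](OC(C)=O)[C@H](C=C(C)C)O)[C@@H](O[Si](C)(C)C(C)(C)C)[C@@H]2C(C)=CC[C@@H]12 | intermediate (not isolated)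
31 | (2R,3S,4S)-2-Az-6-methylhept-5-ene-3,4-diyl diacetate | C=C1[C@H](O[Si](C)(C)C(C)(C)C)C[C@@H]([C@@H](C)[C@H](OC(C)=O)[C@H](C=C(C)C)OC(C)=O)[C@@H](O[Si](C)(C)C(C)(C)C)[C@@H]2C(C)=CC[C@@H]12 | intermediate
32 | (3aS,4R,5S,7R,8aR)-5-[(2R,3S,4S)-3,4-bis(acetyloxy)-6-methylhept-5-en-2-yl]-3-methyl-8-methylidene-1,3a,4,5,6,7,8,8a-octahydroazulene-4,7-diol | C=C1[C@H](O)C[C@@H]([C@@H](C)[C@H](OC(C)=O)[C@H](C=C(C)C)OC(C)=O)[C@@H](O)[C@@H]2C(C)=CC[C@@H]12 | target

Total step count: 22. Longest linear sequence: 21 steps (steps 1–13 and 15–22, from furan-2(5H)-one); step 14 makes the olefination reagent.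

Steps most likely to fail

1. Step 7. The short-lived ylide may be lost to proton shift or dimerization before the moderately reactive acrylate intercepts it, and the addition itself may show little exo/endo preference. The fallback uses an alkyne in place of the alkene and sets C5 afterwards. It sets out from 9: the same Rh2(OAc)4 cyclization is run in the presence of methyl propiolate, a faster dipolarophile that raises no exo/endo question, and should give methyl (3aS,4S,7S,8aR)-3-methyl-8-oxo-1,3a,4,7,8,8a-hexahydro-4,7-epoxyazulene-5-carboxylate F1. Hydrogenation of its strained, conjugated C5=C6 bond (H2, one equivalent, Pd/C, EtOAc) from the exo face should give endo ester 12, and NaOMe/MeOH equilibration brings the route back at 13.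

2. Step 10. Oxygen transfer to the enolate may occur with poor facial selectivity or mainly on the upper face. The fallback accepts the oxidation as it comes and corrects C7 by substitution with inversion. It sets out from 15: the C7 epimer of 16, methyl (3aS,4S,5R,7S,8aR)-4-(TBS-oxy)-7-hydroxy-3-methyl-8-oxo-1,3a,4,5,6,7,8,8a-octahydroazulene-5-carboxylate F2, is converted by a Mitsunobu reaction (4-nitrobenzoic acid, PPh3, DIAD, toluene) into methyl (3aS,4S,5R,7R,8aR)-4-(TBS-oxy)-3-methyl-7-[(4-nitrobenzoyl)oxy]-8-oxo-1,3a,4,5,6,7,8,8a-octahydroazulene-5-carboxylate F3. Methanolysis (K2CO3, MeOH, 0 °C) then comes back to the route at 16.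

3. Step 1. Transfer of the hindered alkenyl group to the poorly reactive butenolide may be outrun by protodeboronation, or may proceed with low enantioselectivity. The fallback replaces asymmetric catalysis by resolution. It sets out from 1: copper-catalysed conjugate addition (isopropenylmagnesium bromide, CuI, Me3SiCl, THF, −78 °C) should give racemic 4-(prop-1-en-2-yl)oxolan-2-one F4. Ring-opening with (S)-1-phenylethylamine and AlMe3 gives two diastereomeric hydroxy amides, of which (3S)-3-(hydroxymethyl)-4-methyl-N-[(1S)-1-phenylethyl]pent-4-enamide F5 is separated by chromatography or crystallization. Heating F5 with aqueous H2SO4 in dioxane closes the lactone again and comes back to the route at 2.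

Further compounds
F1 | step 7 | methyl (3aS,4S,7S,8aR)-3-methyl-8-oxo-1,3a,4,7,8,8a-hexahydro-4,7-epoxyazulene-5-carboxylate | O=C1[C@@H]2C=C(C(=O)OC)[C@@H](O2)[C@@H]3C(C)=CC[C@@H]13
F2 | step 10 | methyl (3aS,4S,5R,7S,8aR)-4-(TBS-oxy)-7-hydroxy-3-methyl-8-oxo-1,3a,4,5,6,7,8,8a-octahydroazulene-5-carboxylate | O=C1[C@@H](O)C[C@@H](C(=O)OC)[C@@H](O[Si](C)(C)C(C)(C)C)[C@@H]2C(C)=CC[C@@H]12
F3 | step 10 | methyl (3aS,4S,5R,7R,8aR)-4-(TBS-oxy)-3-methyl-7-[(4-nitrobenzoyl)oxy]-8-oxo-1,3a,4,5,6,7,8,8a-octahydroazulene-5-carboxylate | O=C1[C@H](OC(=O)c3ccc(cc3)[N+](=O)[O-])C[C@@H](C(=O)OC)[C@@H](O[Si](C)(C)C(C)(C)C)[C@@H]2C(C)=CC[C@@H]12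
F4 | step 1 | racemic 4-(prop-1-en-2-yl)oxolan-2-one | O=C1OCC(C(C)=C)C1
F5 | step 1 | (3S)-3-(hydroxymethyl)-4-methyl-N-[(1S)-1-phenylethyl]pent-4-enamide | C=C(C)[C@@H](CO)CC(=O)N[C@@H](C)c1ccccc1
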